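## Structural features

The target 31 is a C42 stilbenoid trimer built on a hexasubstituted benzene, ring A (atoms a1 to a6): a1 and a3 carry the two furan oxygens, a2 the only ring hydrogen, a4 and a6 the C3 carbons of two 2,3-dihydrofurans, and a5 a methylene. Each dihydrofuran bears a 4-hydroxyphenyl group on its oxygen-bearing carbon (Ca, Cd) and an aryl group on C3 (Cb on a6, Cc on a4), trans to each other; all four centres are R, so ring A and its two furans form a C2-symmetric subunit with the axis through a2 and a5. The 3,5-dihydroxyphenyl group on Cc (ring B) is bonded through its ortho carbon to a methine Ce, which carries a 2,4-dihydroxyphenyl ring and is joined by the a5 methylene back to ring A, closing a dibenzo-fused seven-membered ring. Ce (R) is the fifth stereocentre; it stands 1,3 to Cc across ring B, and its aryl group lies on the face of the Cc hydrogen. The fragile sites are the benzylic Ca–O and Cd–O bonds (ionisation under acid, quinone methide formation in the free phenols, hydrogenolysis), the doubly benzylic Cb–H and Cc–H (base-induced β-elimination of the ring A phenoxide), and the six electron-rich aromatic rings with their eight phenolic hydroxyl groups. The real difficulty is to place two trans-dihydrofurans on a crowded benzene without passing through benzylic cations, and then to close the seven-membered ring with control of Ce. The key step exploits the a2 hydrogen: it sits between the two carbons that must become C–O, so in a 4,6-dibromide it is the most acidic ring hydrogen, and the local C2 symmetry lets both O–ring A bonds form in one operation from two identical arms.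

## Logic of the disconnections

31 from 30. The eight O–H bonds are traced back to O–CH3. Methyl ethers tolerate every organometallic, hydride and lithium amide step and keep the aryl building blocks commercial. The demand is a final eightfold Lewis-acid dealkylation that leaves the two benzylic C–O bonds intact.

30 from 29. The bond between Ce and the ortho carbon of ring B is cut. A cation at Ce is stabilised by the ortho,para-dimethoxyphenyl group, and ring B is a nucleophilic arene held in reach. The gain is the loss of the seven-membered ring and of the fifth stereocentre, leaving a C2-symmetric bis(furan) with one alkene side chain. Because the axis exchanges the two dimethoxyphenyl rings of 29, attack by either gives 30, so no differentiation of identical rings is needed. The forward step must protonate the alkene carbon next to ring A, close the ring faster than the furans ionise, and place the Ce aryl group pseudo-axial.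

29 from 25 and 28 (28 from 27, 27 from 26). The alkene C=C bond is cut. A phosphonium ylide is chosen over a phosphonate anion because it is far less basic, which matters for 25, whose Cb–H and Cc–H are acidified by the ortho formyl group. The alkene geometry is irrelevant, since step 20 destroys it.

25 from 24 from 23. Only the oxidation level and the silyl group at the a5 carbon change. This carbon is carried as a silyl ether because an ester or nitrile there would be attacked by the neighbouring alkoxides of the arms in steps 12 and 15.

23 from 19 (through 22, 21 and 20). Both O–ring A bonds are cut, opening both dihydrofurans at once. The bonds form at sp2 carbon, so the four stereocentres can be set on open chains and carried through unchanged. The gain is a C2-symmetric dibromide with two identical acyclic arms. The demand is that each alkoxide adds to the aryne carbon next to its own arm and that the second aryne arises from the anion left by the first addition.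

19 from 18, and 18 through 17 from 15 and 16. The carbinol C–H bond is cut first (hydride addition to the ketone), then the Ca–aryl bond (addition of 16 to the aldehyde). The carbinol is made by reduction because, with ring A as the largest α-substituent, the Felkin–Anh model gives the required (1R) centre from hydride addition to 18 and the wrong epimer from aryl addition to 15. The cost is an oxidation–reduction pair. The demand is that the enolisable α-centre of 15 and 18 is not epimerised.

15 from 13 (through 14), and 13 from 11 and 12. The aldehyde is traced to a nitromethyl group, and the two Cb–aryl bonds are cut to a bis(nitroalkene) and two molecules of 12. Both centres are then set in one catalyst-controlled double conjugate addition, which gives the C2 isomer and sends most of the minor enantiomeric pathway into a separable meso isomer. The demand is aryl transfer to a β-carbon flanked by two ortho substituents.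

11 from 9 and 10. The two nitroalkene C=C bonds are cut to a dialdehyde and two molecules of 10.

9 from 1 through 8, 7, 6, 5, 4, 3 and 2. Only functional groups change. The bromines are introduced first, where the two methyl groups direct them. The central carbon is kept at the carboxyl level (no benzylic hydrogen) while the methyl groups are brominated and oxidised. The aldehydes are then masked so that the ester can be reduced and silylated.

## Other disconnections considered

Alternative 1: The cut runs through ring B: its bonds to Cc and to the future Ce are both broken, so that ring B is added as the aryne A4 to the ring A-fused β-keto ester A2. In the forward sense, fluoride would release A4 from the silyl triflate A3, the enolate of A2 would add to it, and the aryl anion would add to the ketone and fragment, expanding the indanone to the dibenzocycloheptenone ester A1.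
- In favour: one step attaches ring B and closes the seven-membered ring from two small fragments. The methoxy group beside the triple bond of A4 should direct the enolate carbon to the distal aryne carbon, giving the right oxygen pattern. The ketone of A1 is a natural handle for the 2,4-dioxygenated aryl group.
- Against: A1 is racemic and holds none of the five stereocentres. Cc must still become part of a trans-dihydrofuran with Cd, and Ce must be arylated and deoxygenated with control relative to Cc. Ring A of A1 lacks the second furan, whose C3 carbon would have to be introduced late at the most crowded ring position.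
- Comparison: on structure, it matches the dibenzocycloheptane core but makes no use of the C2-symmetric bis(furan) unit that step 15 builds in one two-directional operation. On mechanism, aryne insertion into β-keto esters is the equal or the better of step 15 in precedent. On step economy, it reaches the carbocyclic core in fewer steps (a point in its favour), but the total would be longer because every stereocentre and one furan remain to be made.

Alternative 2: The cut separates ring A from Cc and the furan oxygen from Cd, leading back to the iodophenol–diarylalkyne A6, in which Ce is already set. Forward, oxidative addition of zerovalent palladium (from Pd(OAc)2) into the C–I bond of A6, 7-exo-dig carbopalladation of the tethered alkyne and C–O reductive elimination with the neighbouring phenoxide would give the tetracycle A5.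
- In favour: two rings, one of them seven-membered, and two bonds form in one catalytic step. The alkyne of A6 is assembled by cross-coupling. Ce is fixed early on an open chain, which is as good as or better than creating it in a late ring closure.
- Against: A5 is an aromatic benzofuran, so Cc and Cd do not yet exist as stereocentres. They would have to come from reduction of a tetrasubstituted, electron-rich furan double bond, which normally gives the cis isomer and would need a later epimerisation, with only the remote Ce to choose the face. The carbopalladation must outrun protodehalogenation. The second furan on ring A is again missing.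
- Comparison: on structure, A5 contains more of the carbon framework than 23, but with two stereocentres flattened, whereas 23 holds four of the five in final form. On mechanism, the cascade forms more bonds per step (better on that point) but depends on a less common vinyl C–O reductive elimination, while step 15 uses two ordinary alkoxide–aryne additions. On step economy, it is shorter to the core and longer in total.

Alternative 3: Ring B is grown rather than carried in: four of its C–C bonds are cut, leading back to the cycloheptenyl diazomethyl ketone A8 and the siloxyalkyne A9. Forward, photochemical Wolff rearrangement of A8, [2+2] cycloaddition with A9, four-electron ring opening and six-electron ring closure would end in the mono-silylated resorcinol A7.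
- In favour: both oxygens of ring B are placed regiospecifically without electrophilic substitution. The conditions are neutral, so Cc, Cd and Ce, all present in A8, should survive; in this respect it is the equal of step 15. The two ring B oxygens emerge differentiated.
- Against: the difficulty is moved into A8, a seven-membered ring with three stereocentres fused to a dihydrobenzofuran, which must be made without ring B, the group that makes that ring easy to close. In A8, Ce is the γ-position of the enone and benzylic, and Cc is allylic and benzylic, so both are prone to epimerisation or double-bond migration. The ring that is built is a plain 3,5-dioxygenated phenyl, available in the chosen route as the commercial 12. The second furan is again absent.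
- Comparison: on structure, it addresses the least demanding ring. On mechanism, the pericyclic cascade is well precedented and, in functional-group tolerance, the equal or the better of step 15. On step economy, it is clearly longer and linear.

Key step: step 15

Remark on the chemistry: the stereodescriptors of 19, 23 and 31 agree with one another (all stereocentres R, both furans trans); 29 is carried as an E/Z mixture because its geometry is lost in step 20; 16 is taken as the commercial THF solution.

## Steps

Step 1
Reactants: 1 2,6-dimethylbenzoic acid
Product: 2 3,5-dibromo-2,6-dimethylbenzoic acid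
Conditions: NBS (2.2 equiv), conc. H2SO4, rt → 50 °C
Reagents that add atoms: N-bromosuccinimide, O=C1CCC(=O)N1Br
Why: Electrophilic aromatic bromination; C3 and C5 are ortho/para to the methyl groups and meta to the carboxyl group, while C4 is meta to both methyls, so the 3,5-dibromide should form and C4 keeps the future a2 hydrogen.

Step 2
Reactants: 2 3,5-dibromo-2,6-dimethylbenzoic acid
Product: 3 methyl 3,5-dibromo-2,6-dimethylbenzoate
Conditions: MeI, K2CO3, DMF, rt
Reagents that add atoms: iodomethane, CI
Why: Alkylative esterification of the carboxylate (SN2 at methyl) avoids attack at the hindered carboxyl carbon of a 2,6-disubstituted benzoic acid.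

Step 3
Reactants: 3 methyl 3,5-dibromo-2,6-dimethylbenzoate
Product: 4 methyl 3,5-dibromo-2,6-bis(bromomethyl)benzoate
Conditions: NBS (2.2 equiv), AIBN (cat.), PhCF3, reflux
Reagents that add atoms: N-bromosuccinimide, O=C1CCC(=O)N1Br
Why: Wohl–Ziegler bromination; the ester carbon has no benzylic hydrogen, so only the two methyl groups react, and each flanked methyl should stop at the monobromide.

Step 4
Reactants: 4 methyl 3,5-dibromo-2,6-bis(bromomethyl)benzoate
Product: 5 methyl 3,5-dibromo-2,6-diformylbenzoate
Conditions: N-methylmorpholine N-oxide (5 equiv), 4 Å molecular sieves, MeCN, rt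
Reagents that add atoms: N-methylmorpholine N-oxide, C[N+]1([O-])CCOCC1
Why: Kornblum-type oxidation: the amine oxide oxygen displaces the benzylic bromide and the alkoxyammonium salt eliminates to the aldehyde; the anhydrous medium avoids phthalide formation with the neighbouring ester.

Step 5
Reactants: 5 methyl 3,5-dibromo-2,6-diformylbenzoate
Product: 6 methyl 3,5-dibromo-2,6-bis(dimethoxymethyl)benzoate
Conditions: HC(OMe)3 (4 equiv), MeOH, p-TsOH (cat.), 50 °C
Reagents that add atoms: trimethyl orthoformate, COC(OC)OC; methanol, CO
Why: Acid-catalysed acetalisation driven by the orthoformate masks both aldehydes so that the ester can be reduced.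

Step 6
Reactants: 6 methyl 3,5-dibromo-2,6-bis(dimethoxymethyl)benzoate
Product: 7 [3,5-dibromo-2,6-bis(dimethoxymethyl)phenyl]methanol
Conditions: i-Bu2AlH (3 equiv), CH2Cl2, −78 → 0 °C; aq. potassium sodium tartrate
Reagents that add atoms: none
Why: The electrophilic aluminium hydride reduces even a 2,6-disubstituted benzoate, while acetals and aryl bromides are inert; 7 is taken on without chromatography to avoid acid-induced closure to a cyclic mixed acetal.

Step 7
Reactants: 7 [3,5-dibromo-2,6-bis(dimethoxymethyl)phenyl]methanol
Product: 8 tert-butyl{[3,5-dibromo-2,6-bis(dimethoxymethyl)phenyl]methoxy}dimethylsilane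
Conditions: TBSCl, imidazole, DMF, rt
Reagents that add atoms: tert-butyldimethylsilyl chloride, CC(C)(C)[Si](C)(C)Cl
Why: Standard silylation of a primary alcohol; the silyl ether is inert to the organomagnesium, hydride and lithium amide reagents used later and cannot be attacked by the alkoxides of the arms.

Step 8
Reactants: 8 tert-butyl{[3,5-dibromo-2,6-bis(dimethoxymethyl)phenyl]methoxy}dimethylsilane
Product: 9 4,6-dibromo-2-{[(tert-butyldimethylsilyl)oxy]methyl}benzene-1,3-dicarbaldehyde
Conditions: PPTS (cat.), acetone/H2O, 40 °C
Reagents that add atoms: water, O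
Why: Mild acid hydrolysis of the dimethyl acetals; a primary tert-butyldimethylsilyl ether should survive pyridinium tosylate in wet acetone.

Step 9
Reactants: 9 4,6-dibromo-2-{[(tert-butyldimethylsilyl)oxy]methyl}benzene-1,3-dicarbaldehyde; 10 nitromethane
Product: 11 tert-butyl({3,5-dibromo-2,6-bis[(E)-2-nitroethenyl]phenyl}methoxy)dimethylsilane
Conditions: 10 (40 equiv) as solvent, NH4OAc (1 equiv), 90 °C
Reagents that add atoms: nitromethane (second equivalent of 10), C[N+](=O)[O-]
Why: Twofold Henry condensation with dehydration in the flask; each of the two aldehydes takes up one molecule of 10, so two equivalents are built in, and the conjugated E-nitroalkenes are the thermodynamic products.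

Step 10
Reactants: 11 tert-butyl({3,5-dibromo-2,6-bis[(E)-2-nitroethenyl]phenyl}methoxy)dimethylsilane; 12 3,5-dimethoxyphenylboronic acid
Product: 13 tert-butyl({3,5-dibromo-2,6-bis[(1R)-1-(3,5-dimethoxyphenyl)-2-nitroethyl]phenyl}methoxy)dimethylsilane
Conditions: 12 (5 equiv), [Rh(C2H4)2Cl]2 (5 mol %), (3aR,6aR)-3,6-diphenyl-1,3a,4,6a-tetrahydropentalene (11 mol %), KHF2, toluene/H2O, 60 °C
Reagents that add atoms: 3,5-dimethoxyphenylboronic acid (second equivalent of 12), COc1cc(B(O)O)cc(OC)c1
Why: Rhodium-catalysed asymmetric conjugate arylation of nitroalkenes: the aryl group passes from boron to the diene-bound monovalent rhodium and is delivered to the Re face of each β-carbon (C=C–N over ring A over H), setting both Cb centres as R under catalyst control, with one molecule of 12 consumed per arm. The diene antipode named is the one expected to give this sense, and the other antipode would be used if a single-arm model showed the opposite. Two independent additions give the C2 isomer, with most of the minor pathway ending in the separable meso isomer; aryl bromides are inert to monovalent rhodium under these conditions.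

Step 11
Reactants: 13 tert-butyl({3,5-dibromo-2,6-bis[(1R)-1-(3,5-dimethoxyphenyl)-2-nitroethyl]phenyl}methoxy)dimethylsilane
Product: 15 (2R,2'R)-2,2'-(4,6-dibromo-2-{[(tert-butyldimethylsilyl)oxy]methyl}-1,3-phenylene)bis[2-(3,5-dimethoxyphenyl)acetaldehyde], via disodium bis(nitronate) 14 (not isolated)
Conditions: NaOMe, MeOH/THF, 0 °C; then aq. TiCl3, NH4OAc buffer (pH 5–6), 0 °C → rt
Reagents that add atoms: water, O
Why: Reductive Nef reaction: trivalent titanium reduces the nitronate to the imine, which hydrolyses to the aldehyde in a buffered, near-neutral medium, so the enolisable diarylmethine centre should not be epimerised; 15 is used at once.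

Step 12
Reactants: 15 (2R,2'R)-2,2'-(4,6-dibromo-2-{[(tert-butyldimethylsilyl)oxy]methyl}-1,3-phenylene)bis[2-(3,5-dimethoxyphenyl)acetaldehyde]; 16 4-methoxyphenylmagnesium bromide
Product: 17 (2R,2'R)-2,2'-(4,6-dibromo-2-{[(tert-butyldimethylsilyl)oxy]methyl}-1,3-phenylene)bis[2-(3,5-dimethoxyphenyl)-1-(4-methoxyphenyl)ethan-1-ol] (mixture of epimers at the two carbinol carbons)
Conditions: 16 (3 equiv), LaCl3·2LiCl (30 mol %), THF, −78 °C; aq. NH4Cl
Reagents that add atoms: 4-methoxyphenylmagnesium bromide (second equivalent of 16), COc1ccc([Mg]Br)cc1
Why: Twofold Grignard addition, one molecule of 16 per aldehyde; the lanthanum salt and the low temperature favour addition over enolisation of the acidic α-centre, and the aryl bromides are left alone. The Felkin–Anh model predicts mainly the (1S) carbinols, which are not the ones needed, so the configuration of this centre is not relied on.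

Step 13
Reactants: 17 (2R,2'R)-bis(carbinol), epimer mixture
Product: 18 (2R,2'R)-2,2'-(4,6-dibromo-2-{[(tert-butyldimethylsilyl)oxy]methyl}-1,3-phenylene)bis[2-(3,5-dimethoxyphenyl)-1-(4-methoxyphenyl)ethan-1-one]
Conditions: Dess–Martin periodinane, NaHCO3, CH2Cl2, 0 °C → rt
Reagents that add atoms: none
Why: Buffered hypervalent iodine oxidation converges both carbinol epimers on one diketone under neutral conditions that should not enolise the α-centre.

Step 14
Reactants: 18 (2R,2'R)-diketone
Product: 19 (1R,2R,1'R,2'R)-2,2'-(4,6-dibromo-2-{[(tert-butyldimethylsilyl)oxy]methyl}-1,3-phenylene)bis[2-(3,5-dimethoxyphenyl)-1-(4-methoxyphenyl)ethan-1-ol]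
Conditions: LiAlH4, THF, −78 °C
Reagents that add atoms: none
Why: Felkin–Anh reduction: hydride attacks each ketone anti to the bulky ortho,ortho-disubstituted ring A and past the small α-hydrogen, which should give the (1R) carbinol from the (2R) ketone, the epimer complementary to that from aryl addition in step 12. Aryl bromides and the silyl ether are untouched at −78 °C.

Step 15
Reactants: 19 (1R,2R,1'R,2'R)-dibromo diol
Product: 23 (2R,3R,5R,6R)-4-{[(tert-butyldimethylsilyl)oxy]methyl}-3,5-bis(3,5-dimethoxyphenyl)-2,6-bis(4-methoxyphenyl)-2,3,5,6-tetrahydrobenzo[1,2-b:5,4-b']difuran, via bromoaryne dialkoxide 20 (not isolated), via monocyclised bromoaryllithium 21 (not isolated), via alkoxyaryne alkoxide 22 (not isolated)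
Conditions: lithium 2,2,6,6-tetramethylpiperidide (4.5 equiv, from 2,2,6,6-tetramethylpiperidine and n-BuLi), THF, −78 → 0 °C; aq. NH4Cl
Reagents that add atoms: none
Why: The excess lithium amide first turns both carbinols into lithium alkoxides and then removes the a2 hydrogen, the most acidic on ring A because two bromines flank it; on warming, LiBr is lost to give bromoaryne 20. The alkoxide of the adjacent arm adds 5-exo-dig to the aryne carbon next to its own side chain (first O–ring A bond, first dihydrofuran), which leaves the charge at a2 beside the remaining bromine (21). This 2-bromoaryllithium expels LiBr in turn to give alkoxyaryne 22, and the second alkoxide closes the second dihydrofuran in the same 5-exo-dig mode; the aryl anion between the two oxygens is protonated on work-up. The closest known reaction types are the intramolecular addition of alkoxides to arynes generated with lithium amides and the relay generation of a second aryne from the 2-haloaryl anion left by a first addition to a 1,3-dihaloarene-derived aryne. No stereocentre is formed: both bonds are made at sp2 ring carbons, so the four centres from steps 10 and 14 are carried over with retention, and the trans relation in each furan follows from the (1R,2R) arms. The required regiochemistry is secured by the five-membered tether (attack at the other aryne carbon would need a bridged ring) and reinforced by the bromine, then the alkoxy group, beside the other aryne carbon, which stabilise the developing aryl anion inductively. Capture of the arynes by the amide and deprotonation of the doubly benzylic methines should be slow because of the bulk of the amide, the negative charges already on the substrate and the low temperature.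

Step 16
Reactants: 23 bis(dihydrofuran) silyl ether
Product: 24 [(2R,3R,5R,6R)-3,5-bis(3,5-dimethoxyphenyl)-2,6-bis(4-methoxyphenyl)-2,3,5,6-tetrahydrobenzo[1,2-b:5,4-b']difuran-4-yl]methanol
Conditions: Bu4NF, THF, 0 °C → rt
Reagents that add atoms: none
Why: Fluoride cleaves the Si–O bond; nothing else in 23 is fluoride-sensitive.

Step 17
Reactants: 24 bis(dihydrofuran) benzylic alcohol
Product: 25 (2R,3R,5R,6R)-3,5-bis(3,5-dimethoxyphenyl)-2,6-bis(4-methoxyphenyl)-2,3,5,6-tetrahydrobenzo[1,2-b:5,4-b']difuran-4-carbaldehyde
Conditions: Dess–Martin periodinane, NaHCO3, CH2Cl2, rt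
Reagents that add atoms: none
Why: Neutral oxidation of a hindered benzylic alcohol to the aldehyde without over-oxidation and without acid or base that could open the furans.

Step 18
Reactants: 26 2,4-dimethoxybenzyl alcohol
Product: 27 (2,4-dimethoxybenzyl)triphenylphosphonium bromide
Conditions: PPh3·HBr, MeCN, reflux
Reagents that add atoms: triphenylphosphine hydrobromide, Br.c1ccc(cc1)P(c1ccccc1)c1ccccc1
Why: Electron-rich benzylic alcohols ionise readily under HBr and the cation is captured by the phosphine, which avoids the unstable 2,4-dimethoxybenzyl halide.

Step 19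
Reactants: 25 bis(dihydrofuran) aldehyde; 27 (2,4-dimethoxybenzyl)triphenylphosphonium bromide
Product: 29 (2R,3R,5R,6R)-4-[2-(2,4-dimethoxyphenyl)ethenyl]-3,5-bis(3,5-dimethoxyphenyl)-2,6-bis(4-methoxyphenyl)-2,3,5,6-tetrahydrobenzo[1,2-b:5,4-b']difuran (E/Z mixture), via phosphonium ylide 28 (not isolated)
Conditions: 27, NaN(SiMe3)2, THF, 0 °C; then 25, 0 °C → rt
Reagents that add atoms: none
Why: Wittig olefination with a semi-stabilised ylide, which is far less basic than a phosphonate anion and so should not deprotonate the C3–H bonds that the ortho formyl group acidifies (deprotonation there would open a furan by β-elimination); the E/Z ratio does not matter.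

Step 20
Reactants: 29 bis(dihydrofuran) stilbene (E/Z)
Product: 30 octa-O-methyl ether of the target, (R) at all five stereocentres
Conditions: CF3CO2H, CH2Cl2, 0 °C → rt
Reagents that add atoms: none
Why: Protonation of either alkene isomer at the carbon next to ring A gives the 2,4-dimethoxybenzylic cation at Ce, which either of the two symmetry-equivalent dimethoxyphenyl rings captures at its ortho carbon in an intramolecular Friedel–Crafts alkylation that closes the seven-membered ring. The furans hold the ring in one boat form, in which the aryl group on Ce should go pseudo-axial, away from the peri methoxy group of ring B and on the face of the Cc hydrogen; this is the (R) centre, and both kinetic approach and any acid-mediated equilibration point the same way. The cation forms under much milder acid than is needed to ionise the aryl alkyl ether bonds of the furans.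

Step 21
Reactants: 30 octa-O-methyl ether
Product: 31 CNP0154047.1 (target)
Conditions: BBr3 (excess), CH2Cl2, −78 °C → rt; MeOH, H2O
Reagents that add atoms: none
Why: Lewis-acid cleavage of the eight aryl methyl ethers by bromide attack at methyl; the cyclic benzylic ethers are less basic and more hindered than the anisole oxygens and should survive if the mixture is not warmed beyond room temperature.

## Compound list

1 | 2,6-dimethylbenzoic acid | Cc1cccc(C)c1C(=O)O | starting material
2 | 3,5-dibromo-2,6-dimethylbenzoic acid | Cc1c(Br)cc(Br)c(C)c1C(=O)O | intermediate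
3 | methyl 3,5-dibromo-2,6-dimethylbenzoate | COC(=O)c1c(C)c(Br)cc(Br)c1C | intermediate
4 | methyl 3,5-dibromo-2,6-bis(bromomethyl)benzoate | COC(=O)c1c(CBr)c(Br)cc(Br)c1CBr | intermediate
5 | methyl 3,5-dibromo-2,6-diformylbenzoate | COC(=O)c1c(C=O)c(Br)cc(Br)c1C=O | intermediate
6 | methyl 3,5-dibromo-2,6-bis(dimethoxymethyl)benzoate | COC(=O)c1c(C(OC)OC)c(Br)cc(Br)c1C(OC)OC | intermediate
7 | [3,5-dibromo-2,6-bis(dimethoxymethyl)phenyl]methanol | OCc1c(C(OC)OC)c(Br)cc(Br)c1C(OC)OC | intermediate
8 | tert-butyl{[3,5-dibromo-2,6-bis(dimethoxymethyl)phenyl]methoxy}dimethylsilane | CC(C)(C)[Si](C)(C)OCc1c(C(OC)OC)c(Br)cc(Br)c1C(OC)OC | intermediate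
9 | 4,6-dibromo-2-{[(tert-butyldimethylsilyl)oxy]methyl}benzene-1,3-dicarbaldehyde | CC(C)(C)[Si](C)(C)OCc1c(C=O)c(Br)cc(Br)c1C=O | intermediate
10 | nitromethane | C[N+](=O)[O-] | starting material
11 | tert-butyl({3,5-dibromo-2,6-bis[(E)-2-nitroethenyl]phenyl}methoxy)dimethylsilane | CC(C)(C)[Si](C)(C)OCc1c(/C=C/[N+](=O)[O-])c(Br)cc(Br)c1/C=C/[N+](=O)[O-] | intermediate
12 | 3,5-dimethoxyphenylboronic acid | COc1cc(B(O)O)cc(OC)c1 | starting material
13 | tert-butyl({3,5-dibromo-2,6-bis[(1R)-1-(3,5-dimethoxyphenyl)-2-nitroethyl]phenyl}methoxy)dimethylsilane | CC(C)(C)[Si](C)(C)OCc1c([C@@H](c2cc(OC)cc(OC)c2)C[N+](=O)[O-])c(Br)cc(Br)c1[C@@H](c1cc(OC)cc(OC)c1)C[N+](=O)[O-] | intermediate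
14 | disodium bis(nitronate) of 13 | CC(C)(C)[Si](C)(C)OCc1c([C@@H](c2cc(OC)cc(OC)c2)C=[N+]([O-])[O-])c(Br)cc(Br)c1[C@@H](c1cc(OC)cc(OC)c1)C=[N+]([O-])[O-].[Na+].[Na+] | intermediate
15 | (2R,2'R)-2,2'-(4,6-dibromo-2-{[(tert-butyldimethylsilyl)oxy]methyl}-1,3-phenylene)bis[2-(3,5-dimethoxyphenyl)acetaldehyde] | CC(C)(C)[Si](C)(C)OCc1c([C@@H](c2cc(OC)cc(OC)c2)C=O)c(Br)cc(Br)c1[C@@H](c1cc(OC)cc(OC)c1)C=O | intermediate
16 | 4-methoxyphenylmagnesium bromide (commercial THF solution) | COc1ccc([Mg]Br)cc1 | starting material
17 | (2R,2'R)-2,2'-(4,6-dibromo-2-{[(tert-butyldimethylsilyl)oxy]methyl}-1,3-phenylene)bis[2-(3,5-dimethoxyphenyl)-1-(4-methoxyphenyl)ethan-1-ol], epimer mixture at C1 and C1' | CC(C)(C)[Si](C)(C)OCc1c([C@@H](c2cc(OC)cc(OC)c2)C(O)c2ccc(OC)cc2)c(Br)cc(Br)c1[C@@H](c1cc(OC)cc(OC)c1)C(O)c1ccc(OC)cc1 | intermediate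
18 | (2R,2'R)-2,2'-(4,6-dibromo-2-{[(tert-butyldimethylsilyl)oxy]methyl}-1,3-phenylene)bis[2-(3,5-dimethoxyphenyl)-1-(4-methoxyphenyl)ethan-1-one] | CC(C)(C)[Si](C)(C)OCc1c([C@@H](c2cc(OC)cc(OC)c2)C(=O)c2ccc(OC)cc2)c(Br)cc(Br)c1[C@@H](c1cc(OC)cc(OC)c1)C(=O)c1ccc(OC)cc1 | intermediate
19 | (1R,2R,1'R,2'R)-2,2'-(4,6-dibromo-2-{[(tert-butyldimethylsilyl)oxy]methyl}-1,3-phenylene)bis[2-(3,5-dimethoxyphenyl)-1-(4-methoxyphenyl)ethan-1-ol] | COc1ccc([C@H](O)[C@H](c2cc(OC)cc(OC)c2)c2c(Br)cc(Br)c([C@@H](c3cc(OC)cc(OC)c3)[C@@H](O)c3ccc(OC)cc3)c2CO[Si](C)(C)C(C)(C)C)cc1 | intermediate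
20 | dilithium dialkoxide of the 3-bromoaryne formed from 19 by loss of HBr across a1–a2 | C1([C@@H](c2cc(OC)cc(OC)c2)[C@@H](O[Li])c2ccc(OC)cc2)=C(CO[Si](C)(C)C(C)(C)C)C([C@@H](c2cc(OC)cc(OC)c2)[C@@H](O[Li])c2ccc(OC)cc2)=C(Br)C#C1 | intermediate
21 | monocyclised 2-bromoaryllithium: one (2R,3R)-dihydrofuran closed, lithium at a2, bromine at a3, second arm as lithium alkoxide | [Li]c1c(Br)c([C@@H](c2cc(OC)cc(OC)c2)[C@@H](O[Li])c2ccc(OC)cc2)c(CO[Si](C)(C)C(C)(C)C)c2c1O[C@@H](c1ccc(OC)cc1)[C@@H]2c1cc(OC)cc(OC)c1 | intermediate
22 | alkoxyaryne (triple bond a2–a3) bearing the first dihydrofuran and the second arm as lithium alkoxide | C1#CC([C@@H](c2cc(OC)cc(OC)c2)[C@@H](O[Li])c2ccc(OC)cc2)=C(CO[Si](C)(C)C(C)(C)C)C2=C1O[C@@H](c1ccc(OC)cc1)[C@@H]2c1cc(OC)cc(OC)c1 | intermediate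
23 | (2R,3R,5R,6R)-4-{[(tert-butyldimethylsilyl)oxy]methyl}-3,5-bis(3,5-dimethoxyphenyl)-2,6-bis(4-methoxyphenyl)-2,3,5,6-tetrahydrobenzo[1,2-b:5,4-b']difuran | COc1ccc([C@@H]2Oc3cc4O[C@@H](c5ccc(OC)cc5)[C@H](c5cc(OC)cc(OC)c5)c4c(CO[Si](C)(C)C(C)(C)C)c3[C@H]2c2cc(OC)cc(OC)c2)cc1 | intermediate
24 | [(2R,3R,5R,6R)-3,5-bis(3,5-dimethoxyphenyl)-2,6-bis(4-methoxyphenyl)-2,3,5,6-tetrahydrobenzo[1,2-b:5,4-b']difuran-4-yl]methanol | COc1ccc([C@@H]2Oc3cc4O[C@@H](c5ccc(OC)cc5)[C@H](c5cc(OC)cc(OC)c5)c4c(CO)c3[C@H]2c2cc(OC)cc(OC)c2)cc1 | intermediate
25 | (2R,3R,5R,6R)-3,5-bis(3,5-dimethoxyphenyl)-2,6-bis(4-methoxyphenyl)-2,3,5,6-tetrahydrobenzo[1,2-b:5,4-b']difuran-4-carbaldehyde | COc1ccc([C@@H]2Oc3cc4O[C@@H](c5ccc(OC)cc5)[C@H](c5cc(OC)cc(OC)c5)c4c(C=O)c3[C@H]2c2cc(OC)cc(OC)c2)cc1 | intermediate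
26 | 2,4-dimethoxybenzyl alcohol | COc1ccc(CO)c(OC)c1 | starting material
27 | (2,4-dimethoxybenzyl)triphenylphosphonium bromide | COc1ccc(C[P+](c2ccccc2)(c2ccccc2)c2ccccc2)c(OC)c1.[Br-] | intermediate
28 | (2,4-dimethoxybenzylidene)triphenylphosphorane | COc1ccc(C=P(c2ccccc2)(c2ccccc2)c2ccccc2)c(OC)c1 | intermediate
29 | (2R,3R,5R,6R)-4-[2-(2,4-dimethoxyphenyl)ethenyl]-3,5-bis(3,5-dimethoxyphenyl)-2,6-bis(4-methoxyphenyl)-2,3,5,6-tetrahydrobenzo[1,2-b:5,4-b']difuran, E/Z mixture | COc1ccc([C@@H]2Oc3cc4O[C@@H](c5ccc(OC)cc5)[C@H](c5cc(OC)cc(OC)c5)c4c(C=Cc4ccc(OC)cc4OC)c3[C@H]2c2cc(OC)cc(OC)c2)cc1 | intermediate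
30 | octa-O-methyl ether of the target (all five stereocentres R) | COc1ccc([C@@H]2Oc3cc4c5c(c3[C@H]2c2cc(OC)cc(OC)c2)C[C@H](c2ccc(OC)cc2OC)c2c(OC)cc(OC)cc2[C@H]5[C@H](c2ccc(OC)cc2)O4)cc1 | intermediate
31 | CNP0154047.1 (all five stereocentres R) | Oc1ccc([C@@H]2Oc3cc4c5c(c3[C@H]2c2cc(O)cc(O)c2)C[C@H](c2ccc(O)cc2O)c2c(O)cc(O)cc2[C@H]5[C@H](c2ccc(O)cc2)O4)cc1 | target

## Step count and least certain steps

Total: 21 steps. Longest linear sequence: 20 steps (1 to 31 through steps 1–17 and 19–21; step 18 prepares the phosphonium salt on the side).

Step 15 (key step). The relay may stall or be diverted: the first aryne may be captured by the amide, bromine may be transferred between aryllithium species, or the bromoaryllithium may be protonated before it eliminates. In the product, deprotonation of a doubly benzylic C3–H would open a furan by β-elimination. Fallback: from 19, a copper-catalysed double intramolecular Ullmann etherification (CuI, 3,4,7,8-tetramethyl-1,10-phenanthroline, Cs2CO3, toluene, 110 °C) would form the same two O–ring A bonds by substitution at the two C–Br carbons, without an aryne or strong base and with the same retention at the four stereocentres, and would return to the route at 23.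

Step 10. Aryl transfer may be slow or stop after one arm, because the ortho bromine and the silyloxymethyl-bearing carbon shield both faces of each β-carbon. Fallback: from 9, addition of 3,5-dimethoxyphenylmagnesium bromide would give the bis(diarylmethanol) F1. Oxidation with Dess–Martin periodinane would give the bis(diaryl ketone) F2, and methylenation (Ph3P=CH2 or Cp2TiMe2) the bis(1,1-diarylethene) F3. A catalytic enantioselective hydroboration with pinacolborane (CoCl2, a chiral iminopyridine–oxazoline ligand, NaBHEt3), which distinguishes the twisted ring A from the flat dimethoxyphenyl group, would give the bis(pinacol boronate) F4. Oxidation with NaBO3 would give the primary diol F5, and Dess–Martin oxidation would return to the route at 15, bypassing steps 9–11.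

Step 11. The new α,α-diaryl aldehyde may epimerise by enolisation during its formation or isolation, or the reduction may stop at the oxime. Fallback: from 13, oxidative conversion of the nitromethyl groups with NaNO2/AcOH in DMSO would give the diacid F6, which is far less prone to enolisation. Coupling with N,O-dimethylhydroxylamine would give the bis(Weinreb amide) F7, and addition of 16 would return to the route at 18, bypassing the aldehyde and steps 12–13.

Step 14. Facial selectivity may be poor, or the sense may be opposite to the model, because the two α-aryl groups compete for the anti position; enolisation of the hindered ketone by the hydride would erode Cb. Fallback: the aryl addition of step 12 and the hydride addition of step 14 are stereochemically complementary, so if the sense is reversed, the major epimer of 17 is the required one, and 19 would be obtained from 17 by separation, omitting steps 13 and 14. If the selectivity is merely low, a catalyst-controlled reduction of 18 (oxazaborolidine-catalysed borane reduction) would replace substrate control and return to the route at 19.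

Step 20. The furan benzylic C–O bonds may ionise in competition with alkene protonation, leading to epimerisation or skeletal rearrangement; the cation may be captured intermolecularly; or ring closure may show poor facial selectivity at Ce. Fallback: from 25, Friedel–Crafts acylation of one of the two equivalent dimethoxyphenyl rings with 2,4-dimethoxybenzoyl chloride and SnCl4 would give the keto aldehyde F8. Reductive carbonyl coupling with TiCl4/Zn would close the seven-membered ring as the cycloheptene F9, and hydrogenation (H2, Pd/C) would return to the route at 30. This sequence is longer, the monoacylation is statistical, and the face selectivity of the hydrogenation is uncertain, which is why it is held in reserve.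

## Further compounds

F1 | step 10 | bis(diarylmethanol) from 9 and 3,5-dimethoxyphenylmagnesium bromide (carbinol epimers) | CC(C)(C)[Si](C)(C)OCc1c(C(O)c2cc(OC)cc(OC)c2)c(Br)cc(Br)c1C(O)c1cc(OC)cc(OC)c1
F2 | step 10 | bis(diaryl ketone) | CC(C)(C)[Si](C)(C)OCc1c(C(=O)c2cc(OC)cc(OC)c2)c(Br)cc(Br)c1C(=O)c1cc(OC)cc(OC)c1
F3 | step 10 | bis(1,1-diarylethene) | CC(C)(C)[Si](C)(C)OCc1c(C(=C)c2cc(OC)cc(OC)c2)c(Br)cc(Br)c1C(=C)c1cc(OC)cc(OC)c1
F4 | step 10 | bis(pinacol boronate) of the hydroboration, (R) at both diarylmethine carbons | CC(C)(C)[Si](C)(C)OCc1c([C@@H](c2cc(OC)cc(OC)c2)CB2OC(C)(C)C(C)(C)O2)c(Br)cc(Br)c1[C@@H](c1cc(OC)cc(OC)c1)CB1OC(C)(C)C(C)(C)O1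
F5 | step 10 | (2R,2'R)-2,2'-(4,6-dibromo-2-{[(tert-butyldimethylsilyl)oxy]methyl}-1,3-phenylene)bis[2-(3,5-dimethoxyphenyl)ethan-1-ol] | CC(C)(C)[Si](C)(C)OCc1c([C@@H](c2cc(OC)cc(OC)c2)CO)c(Br)cc(Br)c1[C@@H](c1cc(OC)cc(OC)c1)CO
F6 | step 11 | (2R,2'R)-2,2'-(4,6-dibromo-2-{[(tert-butyldimethylsilyl)oxy]methyl}-1,3-phenylene)bis[2-(3,5-dimethoxyphenyl)acetic acid] | CC(C)(C)[Si](C)(C)OCc1c([C@@H](c2cc(OC)cc(OC)c2)C(=O)O)c(Br)cc(Br)c1[C@@H](c1cc(OC)cc(OC)c1)C(=O)O
F7 | step 11 | bis(N-methoxy-N-methylamide) of F6 | CC(C)(C)[Si](C)(C)OCc1c([C@@H](c2cc(OC)cc(OC)c2)C(=O)N(C)OC)c(Br)cc(Br)c1[C@@H](c1cc(OC)cc(OC)c1)C(=O)N(C)OC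
F0 | step 14 | none | none
F0 | step 15 | none | none
F8 | step 20 | keto aldehyde: 25 carrying a 2,4-dimethoxybenzoyl group at C2 of one 3,5-dimethoxyphenyl ring | COc1ccc([C@@H]2Oc3cc4O[C@@H](c5ccc(OC)cc5)[C@H](c5cc(OC)cc(OC)c5C(=O)c5ccc(OC)cc5OC)c4c(C=O)c3[C@H]2c2cc(OC)cc(OC)c2)cc1
F9 | step 20 | cycloheptene: 30 with a C=C bond between the a5 carbon substituent and Ce | COc1ccc([C@@H]2Oc3cc4c5c(c3[C@H]2c2cc(OC)cc(OC)c2)C=C(c2ccc(OC)cc2OC)c2c(OC)cc(OC)cc2[C@H]5[C@H](c2ccc(OC)cc2)O4)cc1
A1 | alternative 1 | dibenzocycloheptenone ester (racemic at the ester-bearing methine) | COC(=O)C1c2cc(OC)cc(OC)c2C(=O)Cc2cc(OC)cc(OC)c21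
A2 | alternative 1 | methyl 5,7-dimethoxy-2-oxo-2,3-dihydro-1H-indene-1-carboxylate | COC(=O)C1C(=O)Cc2cc(OC)cc(OC)c21
A3 | alternative 1 | 3,5-dimethoxy-2-(trimethylsilyl)phenyl trifluoromethanesulfonate | COc1cc(OC)c([Si](C)(C)C)c(OS(=O)(=O)C(F)(F)F)c1
A4 | alternative 1 | 3,5-dimethoxybenzyne | COC1=CC(OC)=CC#C1
A5 | alternative 2 | tetracyclic 2-(4-methoxyphenyl)benzofuran fused to the seven-membered ring | COc1cc2oc(-c3ccc(OC)cc3)c3c2c(c1)C[C@H](c1ccc(OC)cc1OC)c1c(OC)cc(OC)cc1-3
A6 | alternative 2 | iodophenol–diarylalkyne with Ce in place | COc1cc(O)c(I)c(c1)C[C@H](c1ccc(OC)cc1OC)c1c(OC)cc(OC)cc1C#Cc1ccc(OC)cc1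
A7 | alternative 3 | tetracyclic core with ring B as mono-silylated resorcinol | COc1cc2c3c(c1)C[C@H](c1ccc(OC)cc1OC)c1c(O)cc(O[Si](C(C)C)(C(C)C)C(C)C)cc1[C@H]3[C@H](c1ccc(OC)cc1)O2
A8 | alternative 3 | cycloheptenyl diazomethyl ketone fused to the dihydrobenzofuran | COc1cc2c3c(c1)C[C@H](c1ccc(OC)cc1OC)C=C(C(=O)C=[N+]=[N-])[C@H]3[C@H](c1ccc(OC)cc1)O2
A9 | alternative 3 | (triisopropylsiloxy)acetylene | C#CO[Si](C(C)C)(C(C)C)C(C)C
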